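**Plan**

1. Numbering: C1 is the fully substituted oxirane carbon and bears C7 (the CH2OBz carbon); C6 is the oxirane CH; C2 and C3 carry OAc; C4 and C5 carry OH. α is the face of the C1 oxygen, β the face of C7.
2. Enabling feature: on the six-membered carbocycle, quaternary C1 holds the one-carbon branch C7 and an oxygen lying cis to the C2 oxygen. Apart from the oxirane this is the ring's only cis O/O pair, and it is the pattern left when a benzoic acid ring is dioxygenated at its ipso and ortho carbons.
3. Retrosynthesis: cut O–C6 of the oxirane (C1 hydroxyl displacing a C5,C6 cyclic sulfate), then C5–O and C6–O (osmylation of C5=C6), then C4–O and C3–O (benzyl alcohol opening a C3,C4 epoxide), then the ester C–O bonds, and last C1–O and C2–O, which leaves benzoic acid.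
4. Forward: the carbocycle is the benzene ring of benzoic acid and is never opened. The only ring of the target that is closed is the oxirane (step 11); a dioxolane, a C3,C4 epoxide and a cyclic sulfate serve as temporary rings.
5. Stereochemistry: C1 and C2 come from the enzyme; C3 and C4 from epoxidation anti to the acetonide and inversion at C4; C5 and C6 from osmylation anti to the α oxygens at C1 and C4; C6 is inverted when the oxirane closes.

Key step: step 1

Remark: a benzoate 1,2-dioxygenase strain blocked in the diol dehydrogenase (Cupriavidus necator B9) is taken as obtainable from a culture collection; the NADH it consumes is regenerated inside the cells from fructose.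

**Route**

Step 1
Reactants: 1 benzoic acid
Product: 2 (1S,2R)-1,2-dihydroxycyclohexa-3,5-diene-1-carboxylic acid
Conditions: whole cells of Cupriavidus necator B9 (benzoate 1,2-dioxygenase active, diol dehydrogenase absent), mineral medium, fructose, benzoic acid fed as PhCO2Na, air, pH 7, 30 °C; cell-free broth brought to pH 3 at 0 °C, EtOAc extraction
Reagents that add atoms: dioxygen, O=O
Why: The non-haem iron dioxygenase binds benzoate through its carboxylate, activates O2 at the iron centre with two electrons from NADH and transfers both oxygen atoms suprafacially to the ipso and ortho carbons, so the C1–O and C2–O bonds form on one face and the C3=C4–C5=C6 diene remains. The closest known reaction type is the dioxygenase cis-dihydroxylation of arenes, and the ipso,ortho mode on benzoic acid is established for mutants that lack the diol dehydrogenase. No ring is closed. Both new stereocentres, quaternary C1 and secondary C2, are set by the chiral active site (catalyst control), which exposes one enantiotopic pair of ring carbons and one face to the oxidant and should give the (1S,2R) acid as a single enantiomer. The step needs ipso,ortho site selectivity, one enantiotopic face and no onward oxidation or rearomatisation: carboxylate anchoring in the enzyme secures the first two, the missing dehydrogenase and a cold, brief acidification at work-up secure the last.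

Step 2
Reactants: 2 (1S,2R)-1,2-dihydroxycyclohexa-3,5-diene-1-carboxylic acid; 3 2,2-dimethoxypropane
Product: 4 (3aS,7aR)-2,2-dimethyl-3a,7a-dihydro-1,3-benzodioxole-3a-carboxylic acid (the C1,C2 acetonide of 2)
Conditions: 2,2-dimethoxypropane, TsOH·H2O (cat.), acetone, rt
Reagents that add atoms: 2,2-dimethoxypropane (3), COC(C)(C)OC
Why: Acid-catalysed transketalisation (acetonide formation) is favoured because the cis-1,2-diol can close a cis-fused dioxolane, and with catalytic acid at room temperature it should outrun dehydrative rearomatisation while leaving C1 and C2 untouched.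

Step 3
Reactants: 4 (3aS,7aR)-2,2-dimethyl-3a,7a-dihydro-1,3-benzodioxole-3a-carboxylic acid
Product: 5 [(3aR,7aR)-2,2-dimethyl-3a,7a-dihydro-1,3-benzodioxol-3a-yl]methanol (same spatial arrangement as 4; the C1 descriptor changes only because C7 drops in priority)
Conditions: LiAlH4, THF, 0 °C to rt; H2O then 15% aq NaOH
Reagents that add atoms: none
Why: LiAlH4 reduction of a carboxylic acid to the primary alcohol proceeds through the lithium carboxylate, while the diene (not conjugated to the carboxyl group) and the ketal are inert to hydride, so C7 reaches the alcohol oxidation level without touching a stereocentre.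

Step 4
Reactants: 5 [(3aR,7aR)-2,2-dimethyl-3a,7a-dihydro-1,3-benzodioxol-3a-yl]methanol; 6 benzoyl chloride
Product: 7 [(3aR,7aR)-2,2-dimethyl-3a,7a-dihydro-1,3-benzodioxol-3a-yl]methyl benzoate
Conditions: BzCl, pyridine, DMAP (cat.), CH2Cl2, 0 °C
Reagents that add atoms: benzoyl chloride (6), O=C(Cl)c1ccccc1
Why: Nucleophilic acyl substitution (DMAP-catalysed O-benzoylation) of the primary neopentyl-type alcohol installs the C7 benzoate of the target early, where it also adds bulk on the β face next to C5=C6.

Step 5
Reactants: 7 [(3aR,7aR)-2,2-dimethyl-3a,7a-dihydro-1,3-benzodioxol-3a-yl]methyl benzoate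
Product: 8 (1R,2R,3S,4S)-1-(benzoyloxymethyl)-3,4-epoxy-1,2-O-isopropylidenecyclohex-5-ene-1,2-diol (oxirane on the β face, anti to the dioxolane)
Conditions: mCPBA, NaHCO3, CH2Cl2, 0 °C to rt
Reagents that add atoms: mCPBA (3-chloroperoxybenzoic acid), O=C(OO)c1cccc(Cl)c1
Why: In this Prilezhaev epoxidation the dioxolane shields the α face of both alkenes and the CH2OBz group on quaternary C1 crowds the β face of C5=C6, so the peracid should attack the less hindered, more electron-rich C3=C4 from the β face and set C3 and C4 by substrate control, as is known for arene cis-diol acetonides.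

Step 6
Reactants: 8 (1R,2R,3S,4S)-1-(benzoyloxymethyl)-3,4-epoxy-1,2-O-isopropylidenecyclohex-5-ene-1,2-diol; 9 benzyl alcohol
Product: 10 (1R,2R,3S,4R)-4-benzyloxy-1-(benzoyloxymethyl)-1,2-O-isopropylidenecyclohex-5-ene-1,2,3-triol (3-OH β, 4-OBn α)
Conditions: BnOH (3 equiv), BF3·OEt2 (cat.), CH2Cl2, −30 °C to 0 °C
Reagents that add atoms: benzyl alcohol (9), OCc1ccccc1
Why: In this BF3-activated SN2 opening of a vinyl epoxide the allylic C4–O bond is the weaker one and C3 is screened by the dioxolane, so benzyl alcohol should enter at C4 from the α face with inversion and leave the trans C3-OH(β)/C4-OBn(α) pair, while SN2' attack at C6 is blocked by the adjacent quaternary C1.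

Step 7
Reactants: 10 (1R,2R,3S,4R)-4-benzyloxy-1-(benzoyloxymethyl)-1,2-O-isopropylidenecyclohex-5-ene-1,2,3-triol
Product: 11 (1R,2R,3R,4R)-4-benzyloxy-1-(benzoyloxymethyl)cyclohex-5-ene-1,2,3-triol (1-OH and 2-OH α, 3-OH β; the C3 descriptor changes by priority only)
Conditions: AcOH/H2O 4:1, 50 °C
Reagents that add atoms: none
Why: Acid-catalysed ketal hydrolysis frees the C1 and C2 hydroxyls under conditions that the benzoate and the benzyl ether tolerate, and a shift of the benzoyl group to the tertiary oxygen is thermodynamically unfavourable, so no stereocentre or ester position should change.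

Step 8
Reactants: 11 (1R,2R,3R,4R)-4-benzyloxy-1-(benzoyloxymethyl)cyclohex-5-ene-1,2,3-triol; 12 acetic anhydride
Product: 13 (1R,2R,3S,4R)-2,3-di-O-acetyl-4-O-benzyl-1-(benzoyloxymethyl)cyclohex-5-ene-1,2,3,4-tetrol (tertiary 1-OH free)
Conditions: Ac2O, pyridine, rt
Reagents that add atoms: acetic anhydride (12), CC(=O)OC(C)=O
Why: Selective O-acetylation with Ac2O in pyridine esterifies the two secondary hydroxyls at C2 and C3, whereas the hindered tertiary C1 hydroxyl, which must stay free for the later ring closure, does not react without forcing conditions.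

Step 9
Reactants: 13 (1R,2R,3S,4R)-2,3-di-O-acetyl-4-O-benzyl-1-(benzoyloxymethyl)cyclohex-5-ene-1,2,3,4-tetrol
Product: 14 (1S,2R,3S,4R,5S,6R)-2,3-di-O-acetyl-4-O-benzyl-1-(benzoyloxymethyl)cyclohexane-1,2,3,4,5,6-hexol (5-OH and 6-OH β)
Conditions: OsO4 (cat.), NMO, acetone/H2O 4:1, rt; aq Na2SO3
Reagents that add atoms: osmium tetroxide, O=[Os](=O)(=O)=O; N-methylmorpholine N-oxide, C[N+]1([O-])CCOCC1; water, O
Why: In this catalytic OsO4/NMO cis-dihydroxylation ([3+2] addition, then hydrolysis of the osmate ester) the favoured half-chair has the C2, C3 and C4 substituents equatorial and the C1 hydroxyl pseudoaxial on the α face beside the α C4 benzyloxy group, so the oxidant should add anti to both allylic oxygens on the β face and set C5 and C6 as the β,β cis-diol.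

Step 10
Reactants: 14 (1S,2R,3S,4R,5S,6R)-2,3-di-O-acetyl-4-O-benzyl-1-(benzoyloxymethyl)cyclohexane-1,2,3,4,5,6-hexol
Product: 16 (1R,2R,3S,4S,5R,6R)-2,3-di-O-acetyl-4-O-benzyl-1-(benzoyloxymethyl)cyclohexane-1,2,3,4,5,6-hexol 5,6-cyclic sulfate, via cyclic sulfite 15 (not isolated)
Conditions: SOCl2, Et3N, CH2Cl2, 0 °C; aqueous wash and solvent exchange; then RuCl3·3H2O (cat.), NaIO4, MeCN/H2O, 0 °C
Reagents that add atoms: thionyl chloride, O=S(Cl)Cl; sodium periodate, [Na+].[O-]I(=O)(=O)=O
Why: In this cyclic sulfite formation followed by RuO4-catalysed oxidation to the cyclic sulfate, the cis C5,C6-diol closes a five-membered sulfite much faster than the hindered tertiary C1 hydroxyl (trans-diaxial to C6–O) can react, and the brief catalytic oxidation at 0 °C is of a kind that benzyl ethers and tertiary alcohols are known to survive, with C5 and C6 retained.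

Step 11
Reactants: 16 (1R,2R,3S,4S,5R,6R)-2,3-di-O-acetyl-4-O-benzyl-1-(benzoyloxymethyl)cyclohexane-1,2,3,4,5,6-hexol 5,6-cyclic sulfate
Product: 18 [(1S,2R,3S,4R,5R,6S)-2,3-diacetoxy-4-benzyloxy-5-hydroxy-7-oxabicyclo[4.1.0]heptan-1-yl]methyl benzoate, via epoxy sulfate sodium salt 17 (not isolated)
Conditions: NaH, THF, 0 °C; then H2SO4 (cat.), H2O (2 equiv), THF, rt; aq NaHCO3
Reagents that add atoms: none
Why: In this Payne-type rearrangement of a hydroxy cyclic sulfate the C1 alkoxide lies antiperiplanar to the C6–O bond and displaces it in a 3-exo-tet SN2 closure with inversion at C6 to give the α oxirane, the C5 sulfate monoester is then cleaved at S–O by catalytic acid so that C5 keeps its β oxygen, and reversible acyl shifts to the tertiary alkoxide are uphill and are drained by the irreversible closure.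

Step 12
Reactants: 18 [(1S,2R,3S,4R,5R,6S)-2,3-diacetoxy-4-benzyloxy-5-hydroxy-7-oxabicyclo[4.1.0]heptan-1-yl]methyl benzoate
Product: 19 [(1S,2R,3S,4R,5R,6S)-2,3-diacetoxy-4,5-dihydroxy-7-oxabicyclo[4.1.0]heptan-1-yl]methyl benzoate (CNP0171674.1)
Conditions: H2 (1 atm), Pd/C (10% palladium on carbon), EtOAc, rt
Reagents that add atoms: none
Why: Catalytic hydrogenolysis of the benzyl ether in a neutral solvent should free the C4 hydroxyl without touching the non-benzylic oxirane, the acetates or the benzoate, and no stereocentre is involved.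

**Compound list**

1 | benzoic acid | OC(=O)c1ccccc1 | starting material
2 | (1S,2R)-1,2-dihydroxycyclohexa-3,5-diene-1-carboxylic acid | OC(=O)[C@]1(O)C=CC=C[C@H]1O | intermediate
3 | 2,2-dimethoxypropane | COC(C)(C)OC | starting material
4 | (3aS,7aR)-2,2-dimethyl-3a,7a-dihydro-1,3-benzodioxole-3a-carboxylic acid | OC(=O)[C@@]12OC(C)(C)O[C@@H]1C=CC=C2 | intermediate
5 | [(3aR,7aR)-2,2-dimethyl-3a,7a-dihydro-1,3-benzodioxol-3a-yl]methanol | OC[C@@]12OC(C)(C)O[C@@H]1C=CC=C2 | intermediate
6 | benzoyl chloride | O=C(Cl)c1ccccc1 | starting material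
7 | [(3aR,7aR)-2,2-dimethyl-3a,7a-dihydro-1,3-benzodioxol-3a-yl]methyl benzoate | O=C(OC[C@@]12OC(C)(C)O[C@@H]1C=CC=C2)c1ccccc1 | intermediate
8 | (1R,2R,3S,4S)-1-(benzoyloxymethyl)-3,4-epoxy-1,2-O-isopropylidenecyclohex-5-ene-1,2-diol | O=C(OC[C@@]12OC(C)(C)O[C@@H]1[C@H]1O[C@H]1C=C2)c1ccccc1 | intermediate
9 | benzyl alcohol | OCc1ccccc1 | starting material
10 | (1R,2R,3S,4R)-4-benzyloxy-1-(benzoyloxymethyl)-1,2-O-isopropylidenecyclohex-5-ene-1,2,3-triol | O=C(OC[C@@]12OC(C)(C)O[C@@H]1[C@@H](O)[C@H](OCc1ccccc1)C=C2)c1ccccc1 | intermediate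
11 | (1R,2R,3R,4R)-4-benzyloxy-1-(benzoyloxymethyl)cyclohex-5-ene-1,2,3-triol | O=C(OC[C@@]1(O)[C@H](O)[C@@H](O)[C@H](OCc2ccccc2)C=C1)c1ccccc1 | intermediate
12 | acetic anhydride | CC(=O)OC(C)=O | starting material
13 | (1R,2R,3S,4R)-2,3-di-O-acetyl-4-O-benzyl-1-(benzoyloxymethyl)cyclohex-5-ene-1,2,3,4-tetrol | O=C(OC[C@@]1(O)[C@H](OC(C)=O)[C@@H](OC(C)=O)[C@H](OCc2ccccc2)C=C1)c1ccccc1 | intermediate
14 | (1S,2R,3S,4R,5S,6R)-2,3-di-O-acetyl-4-O-benzyl-1-(benzoyloxymethyl)cyclohexane-1,2,3,4,5,6-hexol | O=C(OC[C@@]1(O)[C@H](OC(C)=O)[C@@H](OC(C)=O)[C@H](OCc2ccccc2)[C@@H](O)[C@H]1O)c1ccccc1 | intermediate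
15 | 5,6-cyclic sulfite of 14 (both epimers at sulfur) | O=C(OC[C@@]1(O)[C@H](OC(C)=O)[C@@H](OC(C)=O)[C@H](OCc2ccccc2)[C@H]2OS(=O)O[C@@H]12)c1ccccc1 | intermediate
16 | (1R,2R,3S,4S,5R,6R)-2,3-di-O-acetyl-4-O-benzyl-1-(benzoyloxymethyl)cyclohexane-1,2,3,4,5,6-hexol 5,6-cyclic sulfate | O=C(OC[C@@]1(O)[C@H](OC(C)=O)[C@@H](OC(C)=O)[C@H](OCc2ccccc2)[C@H]2OS(=O)(=O)O[C@@H]12)c1ccccc1 | intermediate
17 | sodium (1S,2R,3S,4S,5R,6S)-2,3-diacetoxy-4-benzyloxy-1-(benzoyloxymethyl)-1,6-epoxycyclohexan-5-yl sulfate | CC(=O)O[C@H]1[C@H](OCc2ccccc2)[C@@H](OS(=O)(=O)[O-])[C@@H]2O[C@]2(COC(=O)c2ccccc2)[C@@H]1OC(C)=O.[Na+] | intermediate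
18 | [(1S,2R,3S,4R,5R,6S)-2,3-diacetoxy-4-benzyloxy-5-hydroxy-7-oxabicyclo[4.1.0]heptan-1-yl]methyl benzoate | CC(=O)O[C@H]1[C@H](OCc2ccccc2)[C@@H](O)[C@@H]2O[C@]2(COC(=O)c2ccccc2)[C@@H]1OC(C)=O | intermediate
19 | [(1S,2R,3S,4R,5R,6S)-2,3-diacetoxy-4,5-dihydroxy-7-oxabicyclo[4.1.0]heptan-1-yl]methyl benzoate (CNP0171674.1) | CC(=O)O[C@H]1[C@H](O)[C@@H](O)[C@@H]2O[C@]2(COC(=O)c2ccccc2)[C@@H]1OC(C)=O | target

**Step count and risks**

Total step count: 12. Longest linear sequence: 12 steps (benzoic acid to the target; the route is fully linear).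

Steps most likely to fail:

Step 11. Once the C1 alkoxide is formed, acetyl and benzoyl groups may migrate before the oxirane closes, and the acid used to cleave the sulfate monoester may open the new oxirane. The fallback sets out from 14 and replaces the sulfate chemistry of steps 10 and 11 by a redox cyclodehydration under neutral conditions (PPh3, diisopropyl azodicarboxylate, THF, 0 °C to rt, Mitsunobu reaction). The cis C5,C6-diol can only form a dioxaphosphorane that reopens, whereas the oxyphosphonium ion at O6 has the C1 hydroxyl antiperiplanar and should be displaced with inversion. Neither a strong base nor an acid is present, no new intermediate arises, and the fallback comes back to the route at 18.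

Step 10. Thionyl chloride may sulfinylate or dehydrate the free tertiary hydroxyl, and the ruthenium oxidant may attack the benzylic CH2 of the ether. The fallback sets out from 14 and differentiates the two new hydroxyls instead of bridging them. TESCl and imidazole in DMF at −20 °C should silylate the equatorial, less hindered C5 hydroxyl to give the 5-O-triethylsilyl ether of 14 F1. MsCl and Et3N in CH2Cl2 at 0 °C should then sulfonylate the axial C6 hydroxyl to give the 6-O-methanesulfonate of that silyl ether F2. NaH in THF at 0 °C should close the oxirane with inversion at C6 to give the 5-O-triethylsilyl ether of 18 F3. HF·pyridine in THF removes the silyl group, and the fallback comes back to the route at 18.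

Step 9. Hydrogen-bonded delivery of the oxidant by the free tertiary hydroxyl may erode the facial selectivity, and slow oxidation of the hindered, electron-poor alkene may leave time for acyl migration. The fallback sets out from 13 and masks the hydroxyl before the oxidation. TESOTf and 2,6-lutidine in CH2Cl2 at −40 °C to 0 °C should give the 1-O-triethylsilyl ether of 13 F4, whose pseudoaxial silyloxy group blocks the α face and offers no hydrogen bond. OsO4 (cat.) with NMO in acetone/H2O should then give the 1-O-triethylsilyl ether of 14 F5 with both new hydroxyls β. HF·pyridine in THF at 0 °C removes the silyl group, and the fallback comes back to the route at 14.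

Further compounds
F0 | step 11 | none | none
F1 | step 10 | 5-O-triethylsilyl ether of 14 | O=C(OC[C@@]1(O)[C@H](OC(C)=O)[C@@H](OC(C)=O)[C@H](OCc2ccccc2)[C@@H](O[Si](CC)(CC)CC)[C@H]1O)c1ccccc1
F2 | step 10 | 6-O-methanesulfonate of the 5-O-triethylsilyl ether of 14 | O=C(OC[C@@]1(O)[C@H](OC(C)=O)[C@@H](OC(C)=O)[C@H](OCc2ccccc2)[C@@H](O[Si](CC)(CC)CC)[C@H]1OS(C)(=O)=O)c1ccccc1
F3 | step 10 | 5-O-triethylsilyl ether of 18 | CC(=O)O[C@H]1[C@H](OCc2ccccc2)[C@@H](O[Si](CC)(CC)CC)[C@@H]2O[C@]2(COC(=O)c2ccccc2)[C@@H]1OC(C)=O
F4 | step 9 | 1-O-triethylsilyl ether of 13 | O=C(OC[C@@]1(O[Si](CC)(CC)CC)[C@H](OC(C)=O)[C@@H](OC(C)=O)[C@H](OCc2ccccc2)C=C1)c1ccccc1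
F5 | step 9 | 1-O-triethylsilyl ether of 14 | O=C(OC[C@@]1(O[Si](CC)(CC)CC)[C@H](OC(C)=O)[C@@H](OC(C)=O)[C@H](OCc2ccccc2)[C@@H](O)[C@H]1O)c1ccccc1
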